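The route hinges on cutting both bonds that flank C8, the oxygen-bearing carbon lying between the 1-arylvinyl carbon C7 on benzene ring A and the allylic CH2 (C9) that leads to the C10=C11 alkene, so that C8–C9 come from a vinylboronate. One palladium-catalysed conjunctive coupling joins an arylvinyl group, the vinylboronate and an alkenyl triflate, forming C7–C8 and C9–C10 and setting C8 as an (S)-C–B bond that is later oxidised with retention. The precursor is a 1-arylvinyllithium (C2–OMOM, C5–OTIPS) made halide-free by tin–lithium exchange, vinylboronic acid pinacol ester and 2-methylprop-1-enyl triflate.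

Key step: step 9

Numbering used: ring A carbons C1–C6 (C1 carries the side chain, C2–OH, C3–OMe, C4–Me, C5–OAc, C6–H); side chain C7(=CH2)–C8(stereocentre)–C9H2–C10H=C11Me2. Ar = 3-methoxy-2-(methoxymethoxy)-4-methyl-5-(triisopropylsilyloxy)phenyl.

Design choices for the precursor:
- C2–O is carried as the MOM acetal, which directs the ring lithiation, chelates the vinyllithium and cannot shift to C7 as a silyl group could.
- C5–O is carried as the TIPS ether, which should withstand the basic and oxidative steps better than a smaller silyl group.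
- The lithium reagent is released from a stannane, so that no lithium halide travels with the borate into the palladium step.

Assumption: which enantiomer of the ferrocenyl bisphosphine gives S at C8 with this borate is assigned on alcohol 17 (MTPA ester analysis) in a first run; the antipodal ligand is used if R is found.

Step 1
Reactants: 1 2,4-dihydroxy-3-methylbenzaldehyde
Product: 2 2-hydroxy-3-methyl-4-(triisopropylsilyloxy)benzaldehyde
Conditions: TIPSCl (1.05 equiv), imidazole (2.2 equiv), DMF, 0 °C → rt
Reagents that add atoms: triisopropylsilyl chloride, CC(C)[Si](Cl)(C(C)C)C(C)C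
Why: Silyl ether formation should go to the 4-hydroxyl of 1 (future C5–O), the one not held in the hydrogen bond to the formyl group, so the two phenols are told apart at the outset.

Step 2
Reactants: 2 2-hydroxy-3-methyl-4-(triisopropylsilyloxy)benzaldehyde
Product: 3 2-methoxy-3-methyl-4-(triisopropylsilyloxy)benzaldehyde
Conditions: MeOH (2 equiv), PPh3 (1.3 equiv), DIAD (1.3 equiv), THF, 0 °C → rt
Reagents that add atoms: methanol, CO
Why: Mitsunobu etherification methylates the acidic, chelated phenol (future C3–OMe) without free base, so the para-formyl aryl silyl ether, which carbonate or alkoxide could cleave or shift, should stay in place.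

Step 3
Reactants: 3 2-methoxy-3-methyl-4-(triisopropylsilyloxy)benzaldehyde
Product: 5 2-methoxy-3-methyl-4-(triisopropylsilyloxy)phenol, via aryl formate 4 (not isolated)
Conditions: mCPBA (1.3 equiv), CH2Cl2, 0 °C → rt; then Et3N, MeOH, rt
Reagents that add atoms: 3-chloroperbenzoic acid, O=C(OO)c1cccc(Cl)c1
Why: Baeyer–Villiger oxidation of a benzaldehyde carrying ortho- and para-oxygen donors proceeds by aryl migration (Dakin-type outcome) and the aryl formate is methanolysed by a little amine base, which places the future C2 oxygen.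

Step 4
Reactants: 5 2-methoxy-3-methyl-4-(triisopropylsilyloxy)phenol
Product: 6 [3-methoxy-4-(methoxymethoxy)-2-methylphenoxy]triisopropylsilane
Conditions: MOMCl (1.5 equiv), iPr2NEt (2 equiv), CH2Cl2, 0 °C → rt
Reagents that add atoms: chloromethyl methyl ether, COCCl
Why: Williamson-type O-alkylation gives the MOM acetal, needed as the directing group of the next step and as a protecting group that cannot undergo a 1,4-silyl shift to the neighbouring vinyllithium later.

Step 5
Reactants: 6 [3-methoxy-4-(methoxymethoxy)-2-methylphenoxy]triisopropylsilane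
Product: 8 1-[3-methoxy-2-(methoxymethoxy)-4-methyl-5-(triisopropylsilyloxy)phenyl]ethanone (Ar–CO–CH3), via aryllithium 7 (not isolated)
Conditions: s-BuLi (1.2 equiv), TMEDA (1.2 equiv), THF, −78 °C; then N-methoxy-N-methylacetamide (1.5 equiv), −78 → 0 °C; aq. NH4Cl
Reagents that add atoms: N-methoxy-N-methylacetamide, CC(=O)N(C)OC
Why: Directed ortho-metalation by the MOM oxygen lithiates its only free ortho position (future C1), the bulky silyloxy group being a poor director toward C6, and the Weinreb ketone synthesis stops at the methyl ketone because the chelated tetrahedral adduct survives until work-up.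

Step 6
Reactants: 8 1-[3-methoxy-2-(methoxymethoxy)-4-methyl-5-(triisopropylsilyloxy)phenyl]ethanone
Product: 9 1-Ar-vinyl trifluoromethanesulfonate (Ar–C(OTf)=CH2)
Conditions: KN(SiMe3)2 (1.1 equiv), THF, −78 °C; then PhNTf2 (1.15 equiv), −78 → 0 °C; aq. NH4Cl
Reagents that add atoms: N-phenylbis(trifluoromethanesulfonimide), O=S(=O)(N(c1ccccc1)S(=O)(=O)C(F)(F)F)C(F)(F)F
Why: The acetyl methyl group is the only enolisable position, so enolate O-sulfonylation (enol triflate formation) can give only the terminal alkenyl triflate.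

Step 7
Reactants: 9 1-Ar-vinyl trifluoromethanesulfonate
Product: 10 trimethyl(1-Ar-vinyl)stannane (Ar–C(SnMe3)=CH2)
Conditions: Me3SnSnMe3 (1.2 equiv), Pd(PPh3)4 (5 mol %), LiCl (5 equiv), THF, 65 °C; aqueous KF work-up, Et3N-deactivated silica
Reagents that add atoms: hexamethylditin, C[Sn](C)(C)[Sn](C)(C)C
Why: Palladium-catalysed stannylation of an alkenyl triflate with a distannane (oxidative addition, tin-to-palladium transmetalation, reductive elimination) gives a storable alkenylstannane from which the lithium reagent can be set free without any halide.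

Step 8
Reactants: 11 isobutyraldehyde
Product: 12 2-methylprop-1-enyl trifluoromethanesulfonate
Conditions: Tf2O (1.1 equiv), 2,6-di-tert-butyl-4-methylpyridine (1.2 equiv), CH2Cl2, reflux; distil
Reagents that add atoms: trifluoromethanesulfonic anhydride, O=S(=O)(OS(=O)(=O)C(F)(F)F)C(F)(F)F
Why: O-Sulfonylation of the aldehyde and removal of its single alpha proton by the hindered, non-nucleophilic pyridine (alkenyl triflate synthesis from an enolisable aldehyde) can give only one alkene, with no E/Z question because the far terminus carries two methyl groups.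

Step 9
Reactants: 10 trimethyl(1-Ar-vinyl)stannane; 13 vinylboronic acid pinacol ester; 12 2-methylprop-1-enyl trifluoromethanesulfonate
Product: 16 2-[(3S)-2-Ar-6-methylhepta-1,5-dien-3-yl]-4,4,5,5-tetramethyl-1,3,2-dioxaborolane, via vinyllithium 14 (not isolated), via lithium borate 15 (not isolated)
Conditions: 10 (1.05 equiv), n-BuLi (1.0 equiv, hexanes), THF, −78 °C; 13 (1.0 equiv), −78 °C → rt; remove volatiles; Pd(OAc)2 (3 mol %), MandyPhos ligand 2,2′-bis[α-(dimethylamino)benzyl]-1,1′-bis(diphenylphosphino)ferrocene (single enantiomer, 3.6 mol %), 12 (1.2 equiv), THF, 60 °C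
Reagents that add atoms: none
Why: n-BuLi exchanges the Me3Sn group for lithium (tin–lithium exchange, no halide formed) and vinyllithium 14 adds to the boron of 13 to give bis(alkenyl)borate 15; zerovalent palladium, formed from Pd(OAc)2 and the bisphosphine, inserts into the C–O bond of triflate 12, and the resulting cationic alkenyl complex of divalent palladium binds the unsubstituted vinyl group of 15. The 1-arylvinyl group then moves from boron to the boron-bearing vinyl carbon (new C7–C8 bond) on the face opposite palladium, which takes the CH2 (C9), and reductive elimination joins C9 to C10. The closest known reaction type is the palladium-catalysed enantioselective conjunctive cross-coupling of vinylboron ate complexes with alkenyl triflates, in its bis(alkenyl)borate form where the more substituted alkenyl group migrates. No ring is closed; the one new stereocentre, C8, is set by the chiral bisphosphine–palladium complex, which selects one enantiotopic face of the bound vinyl group, and the ligand enantiomer is the one that leads to S. The step needs palladium to activate the plain vinyl group and not the 1-arylvinyl group, which the 1,1-disubstitution and the ortho-OMOM aryl ring of the latter should secure, and it needs the metallate shift to outrun direct alkenyl transfer to palladium, which the cationic, halide-free metal centre and the wide-bite-angle ligand favour.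

Step 10
Reactants: 16 2-[(3S)-2-Ar-6-methylhepta-1,5-dien-3-yl]-4,4,5,5-tetramethyl-1,3,2-dioxaborolane
Product: 17 (3S)-2-Ar-6-methylhepta-1,5-dien-3-ol
Conditions: NaBO3·4H2O (5 equiv), THF/H2O (1:1), rt
Reagents that add atoms: sodium perborate tetrahydrate, O.O.O.O.O.O.[Na+].[Na+].O[B-]1(O)OO[B-](O)(O)OO1
Why: Peroxide oxidation of the boronate moves C8 from boron to oxygen with retention, so (S)-C–B becomes (S)-C–O, and perborate is mild enough for the aryl silyl ether.

Step 11
Reactants: 17 (3S)-2-Ar-6-methylhepta-1,5-dien-3-ol; 18 angelic acid [(2Z)-2-methylbut-2-enoic acid]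
Product: 20 (3S)-2-Ar-6-methylhepta-1,5-dien-3-yl (2Z)-2-methylbut-2-enoate, via mixed anhydride 19 (not isolated)
Conditions: 18 (3 equiv), 2,4,6-trichlorobenzoyl chloride (3 equiv), Et3N (6 equiv), toluene, rt; then 17, 75 °C
Reagents that add atoms: none
Why: Yamaguchi-type mixed-anhydride acylation run without DMAP delivers the angeloyl group to the neutral alcohol at the less hindered carbonyl, which avoids the nucleophile-catalysed Z-to-E isomerisation to the tiglate and avoids an alkoxide that could start an anionic oxy-Cope rearrangement of the 3-hydroxy-1,5-diene, while C8 is not touched.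

Step 12
Reactants: 20 (3S)-2-Ar-6-methylhepta-1,5-dien-3-yl (2Z)-2-methylbut-2-enoate
Product: 22 (3S)-2-[5-acetoxy-3-methoxy-2-(methoxymethoxy)-4-methylphenyl]-6-methylhepta-1,5-dien-3-yl (2Z)-2-methylbut-2-enoate, via C5 phenol 21 (not isolated)
Conditions: TBAF (1.2 equiv), AcOH (1.2 equiv), THF, 0 °C → rt; then Ac2O (3 equiv), pyridine (5 equiv), rt
Reagents that add atoms: acetic anhydride, CC(=O)OC(C)=O
Why: Buffered fluoride cleaves the aryl silyl ether (Si–F bond formation, phenol as leaving group) and the freed C5 phenol is O-acetylated in the same flask, conditions to which the MOM acetal and the angelate should be inert.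

Step 13
Reactants: 22 (3S)-2-[5-acetoxy-3-methoxy-2-(methoxymethoxy)-4-methylphenyl]-6-methylhepta-1,5-dien-3-yl (2Z)-2-methylbut-2-enoate
Product: 24 (3S)-2-(5-acetoxy-2-hydroxy-3-methoxy-4-methylphenyl)-6-methylhepta-1,5-dien-3-yl (2Z)-2-methylbut-2-enoate (CNP0305991.1), via aryl trimethylsilyl ether 23 (not isolated)
Conditions: Me3SiOTf (3 equiv), 2,2′-bipyridyl (4.5 equiv), CH2Cl2, 0 °C → rt; then H2O, rt
Reagents that add atoms: none
Why: Silyl triflate/2,2′-bipyridyl cleavage of an aromatic MOM ether exchanges the acetal for an aryl silyl ether that water then hydrolyses, so no protic acid meets the aryl acetate, the allylic angelate or the two alkenes and the C2 phenol appears only at neutral work-up.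

Compound list
1 | 2,4-dihydroxy-3-methylbenzaldehyde | Cc1c(O)ccc(C=O)c1O | starting material
2 | 2-hydroxy-3-methyl-4-(triisopropylsilyloxy)benzaldehyde | Cc1c(O[Si](C(C)C)(C(C)C)C(C)C)ccc(C=O)c1O | intermediate
3 | 2-methoxy-3-methyl-4-(triisopropylsilyloxy)benzaldehyde | COc1c(C=O)ccc(O[Si](C(C)C)(C(C)C)C(C)C)c1C | intermediate
4 | 2-methoxy-3-methyl-4-(triisopropylsilyloxy)phenyl formate | COc1c(OC=O)ccc(O[Si](C(C)C)(C(C)C)C(C)C)c1C | intermediate (not isolated)
5 | 2-methoxy-3-methyl-4-(triisopropylsilyloxy)phenol | COc1c(O)ccc(O[Si](C(C)C)(C(C)C)C(C)C)c1C | intermediate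
6 | [3-methoxy-4-(methoxymethoxy)-2-methylphenoxy]triisopropylsilane | COCOc1ccc(O[Si](C(C)C)(C(C)C)C(C)C)c(C)c1OC | intermediate
7 | [3-methoxy-2-(methoxymethoxy)-4-methyl-5-(triisopropylsilyloxy)phenyl]lithium | [Li]c1cc(O[Si](C(C)C)(C(C)C)C(C)C)c(C)c(OC)c1OCOC | intermediate (not isolated)
8 | 1-[3-methoxy-2-(methoxymethoxy)-4-methyl-5-(triisopropylsilyloxy)phenyl]ethanone | CC(=O)c1cc(O[Si](C(C)C)(C(C)C)C(C)C)c(C)c(OC)c1OCOC | intermediate
9 | 1-[3-methoxy-2-(methoxymethoxy)-4-methyl-5-(triisopropylsilyloxy)phenyl]vinyl trifluoromethanesulfonate | C=C(OS(=O)(=O)C(F)(F)F)c1cc(O[Si](C(C)C)(C(C)C)C(C)C)c(C)c(OC)c1OCOC | intermediate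
10 | trimethyl{1-[3-methoxy-2-(methoxymethoxy)-4-methyl-5-(triisopropylsilyloxy)phenyl]vinyl}stannane | C=C([Sn](C)(C)C)c1cc(O[Si](C(C)C)(C(C)C)C(C)C)c(C)c(OC)c1OCOC | intermediate
11 | isobutyraldehyde | CC(C)C=O | starting material
12 | 2-methylprop-1-enyl trifluoromethanesulfonate | CC(C)=COS(=O)(=O)C(F)(F)F | intermediate
13 | vinylboronic acid pinacol ester | C=CB1OC(C)(C)C(C)(C)O1 | starting material
14 | 1-[3-methoxy-2-(methoxymethoxy)-4-methyl-5-(triisopropylsilyloxy)phenyl]vinyllithium | [Li]C(=C)c1cc(O[Si](C(C)C)(C(C)C)C(C)C)c(C)c(OC)c1OCOC | intermediate (not isolated)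
15 | lithium (1-Ar-vinyl)(vinyl)(pinacolato)borate | [Li+].C=C[B-]1(C(=C)c2cc(O[Si](C(C)C)(C(C)C)C(C)C)c(C)c(OC)c2OCOC)OC(C)(C)C(C)(C)O1 | intermediate (not isolated)
16 | 2-[(3S)-2-Ar-6-methylhepta-1,5-dien-3-yl]-4,4,5,5-tetramethyl-1,3,2-dioxaborolane | C=C(c1cc(O[Si](C(C)C)(C(C)C)C(C)C)c(C)c(OC)c1OCOC)[C@H](CC=C(C)C)B1OC(C)(C)C(C)(C)O1 | intermediate
17 | (3S)-2-Ar-6-methylhepta-1,5-dien-3-ol | C=C(c1cc(O[Si](C(C)C)(C(C)C)C(C)C)c(C)c(OC)c1OCOC)[C@H](CC=C(C)C)O | intermediate
18 | angelic acid, (2Z)-2-methylbut-2-enoic acid | C/C=C(/C)C(=O)O | starting material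
19 | (2Z)-2-methylbut-2-enoic 2,4,6-trichlorobenzoic anhydride | C/C=C(/C)C(=O)OC(=O)c1c(Cl)cc(Cl)cc1Cl | intermediate (not isolated)
20 | (3S)-2-Ar-6-methylhepta-1,5-dien-3-yl (2Z)-2-methylbut-2-enoate | C=C(c1cc(O[Si](C(C)C)(C(C)C)C(C)C)c(C)c(OC)c1OCOC)[C@H](CC=C(C)C)OC(=O)/C(C)=C\C | intermediate
21 | (3S)-2-[5-hydroxy-3-methoxy-2-(methoxymethoxy)-4-methylphenyl]-6-methylhepta-1,5-dien-3-yl (2Z)-2-methylbut-2-enoate | C=C(c1cc(O)c(C)c(OC)c1OCOC)[C@H](CC=C(C)C)OC(=O)/C(C)=C\C | intermediate (not isolated)
22 | (3S)-2-[5-acetoxy-3-methoxy-2-(methoxymethoxy)-4-methylphenyl]-6-methylhepta-1,5-dien-3-yl (2Z)-2-methylbut-2-enoate | C=C(c1cc(OC(C)=O)c(C)c(OC)c1OCOC)[C@H](CC=C(C)C)OC(=O)/C(C)=C\C | intermediate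
23 | (3S)-2-[5-acetoxy-3-methoxy-4-methyl-2-(trimethylsilyloxy)phenyl]-6-methylhepta-1,5-dien-3-yl (2Z)-2-methylbut-2-enoate | C=C(c1cc(OC(C)=O)c(C)c(OC)c1O[Si](C)(C)C)[C@H](CC=C(C)C)OC(=O)/C(C)=C\C | intermediate (not isolated)
24 | (3S)-2-(5-acetoxy-2-hydroxy-3-methoxy-4-methylphenyl)-6-methylhepta-1,5-dien-3-yl (2Z)-2-methylbut-2-enoate, CNP0305991.1 | C=C(c1cc(OC(C)=O)c(C)c(OC)c1O)[C@H](CC=C(C)C)OC(=O)/C(C)=C\C | target

Total step count: 13. Longest linear sequence: 12 steps (steps 1–7 and 9–13, from 1 to 24); step 8 is a one-step side branch.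

Steps most likely to fail

Step 9. The palladium cycle may turn over poorly, an alkenyl group may pass directly from boron to palladium instead of undergoing the metallate shift, or the facial selectivity may be low with the ortho-substituted migrating group. The fallback sets out from stannane 10 and comes back at boronate 16, using a stoichiometric, reagent-controlled 1,2-metallate shift (lithiation–borylation) in place of the catalytic one. Treating 10 with n-BuLi and then 2-isopropoxy-4,4,5,5-tetramethyl-1,3,2-dioxaborolane should give the 1-arylvinyl pinacol boronate F1. 4-Methylpent-3-en-1-ol and N,N-diisopropylcarbamoyl chloride (Et3N, toluene, reflux) give carbamate F2, which s-BuLi/(+)-sparteine (Et2O, −78 °C) should deprotonate enantioselectively to the (R)-lithiated carbamate F3. F3 adds to F1 with retention to give borate F4, and warming with MgBr2·OEt2 should make the arylvinyl group migrate with inversion as the carbamate leaves, which leads to (S)-16.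

Step 11. The Z-configured acyl group may isomerise to the E (tiglate) isomer during activation, or acylation of the hindered C8 hydroxyl may be too slow at a temperature the substrate tolerates. The fallback sets out from alcohol 17 and comes back at angelate 20, building the Z alkene on the ester instead of transferring it. Esterification of 17 with 2-[bis(2,2,2-trifluoroethoxy)phosphoryl]propanoic acid (DCC, DMAP, CH2Cl2) should give phosphonate ester F5. Still–Gennari olefination of F5 with acetaldehyde (KN(SiMe3)2, 18-crown-6, THF, −78 °C) should then give the Z-trisubstituted enoate 20.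

Step 13. The C5 acetate may be lost or transferred, or the Lewis acid may attack the allylic ester, while the doubly flanked acetal is slow to leave. The fallback sets out from angelate 20 and comes back at target 24, taking the acetal off before any aryl acetate exists. Me3SiOTf/2,2′-bipyridyl and then water on 20 should give the C2 phenol F6 with C5 still silylated. TBAF/AcOH then frees the C5 hydroxyl to give hydroquinone F7, which is kept under argon. One equivalent of Ac2O with pyridine at −20 °C should acetylate the open C5 hydroxyl in preference to the C2 hydroxyl, which is flanked by the methoxy group and the branched C7 substituent.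

Further compounds
F1 | step 9 | 2-(1-Ar-vinyl)-4,4,5,5-tetramethyl-1,3,2-dioxaborolane | C=C(B1OC(C)(C)C(C)(C)O1)c1cc(O[Si](C(C)C)(C(C)C)C(C)C)c(C)c(OC)c1OCOC
F2 | step 9 | 4-methylpent-3-en-1-yl N,N-diisopropylcarbamate | CC(C)=CCCOC(=O)N(C(C)C)C(C)C
F3 | step 9 | (1R)-1-lithio-4-methylpent-3-en-1-yl N,N-diisopropylcarbamate (sparteine complex) | [Li][C@H](CC=C(C)C)OC(=O)N(C(C)C)C(C)C
F4 | step 9 | lithium (1-Ar-vinyl)[(1R)-1-(N,N-diisopropylcarbamoyloxy)-4-methylpent-3-en-1-yl](pinacolato)borate | [Li+].C=C(c1cc(O[Si](C(C)C)(C(C)C)C(C)C)c(C)c(OC)c1OCOC)[B-]1(OC(C)(C)C(C)(C)O1)[C@H](CC=C(C)C)OC(=O)N(C(C)C)C(C)C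
F5 | step 11 | (3S)-2-Ar-6-methylhepta-1,5-dien-3-yl 2-[bis(2,2,2-trifluoroethoxy)phosphoryl]propanoate (both epimers at the phosphonate carbon) | C=C(c1cc(O[Si](C(C)C)(C(C)C)C(C)C)c(C)c(OC)c1OCOC)[C@H](CC=C(C)C)OC(=O)C(C)P(=O)(OCC(F)(F)F)OCC(F)(F)F
F6 | step 13 | (3S)-2-[2-hydroxy-3-methoxy-4-methyl-5-(triisopropylsilyloxy)phenyl]-6-methylhepta-1,5-dien-3-yl (2Z)-2-methylbut-2-enoate | C=C(c1cc(O[Si](C(C)C)(C(C)C)C(C)C)c(C)c(OC)c1O)[C@H](CC=C(C)C)OC(=O)/C(C)=C\C
F7 | step 13 | (3S)-2-(2,5-dihydroxy-3-methoxy-4-methylphenyl)-6-methylhepta-1,5-dien-3-yl (2Z)-2-methylbut-2-enoate | C=C(c1cc(O)c(C)c(OC)c1O)[C@H](CC=C(C)C)OC(=O)/C(C)=C\C
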